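**Retrosynthetic overview**

1. Locants for target 29: ring A (pyranone) O1, C2(=O), C3, C4(–O), C5, C6; C7 is the CH2 on C3; ring C (cycloheptane) C8, C9, C10, C14, C15, C16, C17; ring D (cyclopentenone) C10=C11–C12(=O)–C13(Me)2–C14; ring B (dihydropyran) C3, C4, O, C17, C8, C7. Target 29 is (8R,9R,14R,16R,17S). Last disconnection: 29 ⇐ enol ether 27 by epoxidation and hydration of C16=C17.
2. Key disconnection: 27 ⇐ acetyl δ-lactone 25. One base treatment moves the lactone acyl carbon C17 from O14 to C16 (closes ring C), and the resulting diketonate oxygen on C17 then displaces chloride at pyranone C4 (closes ring B through the C4–O bond). Enabling feature: ring C contains O14–C14–C15(=O)–C16–C17(=O), an α'-hydroxy-1,3-diketone (the retron of an O→C acyl shift), and the C17 oxygen is tied to C4 through C17–C8–C7–C3, where C4 is a vinylogous acyl carbon of ring A.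
3. 25 ⇐ lactone 20 + pyranone bromide 7 (enolate alkylation, sets C8). 20 ⇐ dienyl lactone 19 (copper hydride reduction, sets C9) ⇐ ring-closing metathesis of acrylate 18 ⇐ acetylide addition to enone 14 (sets C14).
4. Absolute configuration comes from a ketoreductase reduction of 2,2-dimethylcyclopentane-1,3-dione 8; the temporary carbinol at C12 relays to C14. Bromide 7 comes from 3-methylpentane-2,4-dione 1.
5. Ring order: A (step 2); D is bought with 8; temporary δ-lactone (step 12); C and then B in one operation (step 18). The C4 chloride, the lactone ring and the lower oxidation level at C16/C17 are all removed by steps 18 and 19.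

Key step: step 18

Remark: C16 and C17 of 29 can interconvert through the ring-opened hydroxy-diketone (ring–chain tautomerism, enolisation), so step 19 is run under neutral conditions and aims at kinetic control.

**Step 1**
Reactants: 1 3-methylpentane-2,4-dione
Product: 3 4-methyl-3,5-dioxohexanoic acid, via dilithium dienediolate 2 (not isolated)
Conditions: LDA (2.2 equiv), THF, −78 → 0 °C; CO2 (g), −78 °C; then 1 M HCl
Reagents that add atoms: carbon dioxide, O=C=O
Why: Carboxylation of a β-diketone dianion; the second deprotonation takes place at a terminal methyl group and this more reactive carbanion attacks CO2.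

**Step 2**
Reactants: 3 4-methyl-3,5-dioxohexanoic acid
Product: 4 4-hydroxy-5,6-dimethyl-2H-pyran-2-one
Conditions: (CF3CO)2O, CF3CO2H, 0 → 23 °C; then H2O
Reagents that add atoms: none
Why: Cyclodehydration of a 3,5-dioxo acid (mixed-anhydride activation, O-acylation by the C5 enol), the classical closure to 4-hydroxy-2-pyranones.

**Step 3**
Reactants: 4 4-hydroxy-5,6-dimethyl-2H-pyran-2-one
Product: 5 4-chloro-5,6-dimethyl-2-oxo-2H-pyran-3-carbaldehyde
Conditions: POCl3, DMF, 0 → 60 °C; then ice-water
Reagents that add atoms: N,N-dimethylformamide, CN(C)C=O; phosphoryl chloride, O=P(Cl)(Cl)Cl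
Why: Vilsmeier–Haack reaction; the nucleophilic C3 is formylated and the 4-OH is exchanged for chloride, as known for 4-hydroxy-6-methylpyranone and 4-hydroxycoumarin.

**Step 4**
Reactants: 5 4-chloro-5,6-dimethyl-2-oxo-2H-pyran-3-carbaldehyde
Product: 6 4-chloro-3-(hydroxymethyl)-5,6-dimethyl-2H-pyran-2-one
Conditions: NaBH4, CeCl3·7H2O, MeOH, −78 °C
Reagents that add atoms: none
Why: Luche 1,2-reduction; the hard cerium-modified borohydride reduces the aldehyde without addition–elimination at the β-chloro position.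

**Step 5**
Reactants: 6 4-chloro-3-(hydroxymethyl)-5,6-dimethyl-2H-pyran-2-one
Product: 7 3-(bromomethyl)-4-chloro-5,6-dimethyl-2H-pyran-2-one
Conditions: CBr4, PPh3, CH2Cl2, 0 °C
Reagents that add atoms: tetrabromomethane, BrC(Br)(Br)Br
Why: Appel bromination of a primary allylic-type alcohol under neutral conditions that leave the vinylogous acyl chloride intact.

**Step 6**
Reactants: 8 2,2-dimethylcyclopentane-1,3-dione
Product: 9 (S)-3-hydroxy-2,2-dimethylcyclopentan-1-one
Conditions: (S)-selective ketoreductase (KRED), NADP+ (cat.), i-PrOH, phosphate buffer pH 7, 30 °C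
Reagents that add atoms: none
Why: Enzymatic mono-reduction by a ketoreductase (the enzyme class behind the yeast reductions of 2,2-dialkylcycloalkane-1,3-diones); the enzyme selects the carbonyl face to give the (S)-carbinol and stops at the hydroxy ketone.

**Step 7**
Reactants: 9 (S)-3-hydroxy-2,2-dimethylcyclopentan-1-one
Product: 10 (S)-3-[(tert-butyldimethylsilyl)oxy]-2,2-dimethylcyclopentan-1-one
Conditions: TBSCl, imidazole, DMF, 23 °C
Reagents that add atoms: tert-butyldimethylsilyl chloride, CC(C)(C)[Si](C)(C)Cl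
Why: Standard silylation of a secondary alcohol; the ether later serves as the stereocontrol element for C14.

**Step 8**
Reactants: 10 (S)-3-[(tert-butyldimethylsilyl)oxy]-2,2-dimethylcyclopentan-1-one
Product: 11 (S)-4-[(tert-butyldimethylsilyl)oxy]-5,5-dimethylcyclopent-2-en-1-one
Conditions: IBX, DMSO, 70 °C
Reagents that add atoms: none
Why: IBX dehydrogenation of a ketone to the enone; only one α-position carries hydrogen, and the silyloxy group cannot eliminate because the carbon between it and the carbonyl is quaternary.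

**Step 9**
Reactants: 11 (S)-4-[(tert-butyldimethylsilyl)oxy]-5,5-dimethylcyclopent-2-en-1-one
Product: 12 (S)-4-[(tert-butyldimethylsilyl)oxy]-2-iodo-5,5-dimethylcyclopent-2-en-1-one
Conditions: I2, pyridine, CH2Cl2, 0 → 23 °C
Reagents that add atoms: iodine, II
Why: α-Iodination of the enone by pyridine conjugate addition, enolate iodination and elimination (Baylis–Hillman-type mechanism), well established for 4-silyloxycyclopentenones.

**Step 10**
Reactants: 12 (S)-4-[(tert-butyldimethylsilyl)oxy]-2-iodo-5,5-dimethylcyclopent-2-en-1-one; 13 isopropenylboronic acid pinacol ester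
Product: 14 (S)-4-[(tert-butyldimethylsilyl)oxy]-5,5-dimethyl-2-(prop-1-en-2-yl)cyclopent-2-en-1-one
Conditions: PdCl2(dppf) (5 mol %), K3PO4, THF/H2O, 50 °C
Reagents that add atoms: none
Why: Suzuki–Miyaura coupling of an α-iodoenone with an alkenylboronate, a well-precedented sp2–sp2 coupling.

**Step 11**
Reactants: 14 (S)-4-[(tert-butyldimethylsilyl)oxy]-5,5-dimethyl-2-(prop-1-en-2-yl)cyclopent-2-en-1-one; 15 ethynyltrimethylsilane; 16 acryloyl chloride
Product: 18 (1R,4S)-4-[(tert-butyldimethylsilyl)oxy]-5,5-dimethyl-2-(prop-1-en-2-yl)-1-[(trimethylsilyl)ethynyl]cyclopent-2-en-1-yl acrylate, via lithium tertiary alkoxide 17 (not isolated)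
Conditions: 15, n-BuLi, THF, −78 °C; add 14, −78 °C; then 16, −78 → 0 °C
Reagents that add atoms: none
Why: 1,2-Addition of the lithium acetylide to the non-enolisable ketone should occur on the face opposite the C4 silyloxy group (as in additions to 4-silyloxycyclopentenones), which fixes the quaternary carbinol (1R, the future C14); the hindered lithium alkoxide is then O-acylated in the same flask.

**Step 12**
Reactants: 18 the acrylate from step 11
Product: 19 (6S,7aR)-6-[(tert-butyldimethylsilyl)oxy]-4,7,7-trimethyl-7a-[(trimethylsilyl)ethynyl]-7,7a-dihydrocyclopenta[b]pyran-2(6H)-one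
Conditions: second-generation Grubbs catalyst (H2IMes)(PCy3)Cl2Ru=CHPh (5 mol %), toluene, 80 °C
Reagents that add atoms: none
Why: Ring-closing metathesis of an acrylate with a 1,1-disubstituted alkene gives the β-methyl unsaturated δ-lactone; the silyl-capped alkyne and the trisubstituted ring alkene are too hindered to take part.

**Step 13**
Reactants: 19 the dienyl lactone from step 12
Product: 20 (4R,6S,7aR)-6-[(tert-butyldimethylsilyl)oxy]-4,7,7-trimethyl-7a-[(trimethylsilyl)ethynyl]-4,6,7,7a-tetrahydrocyclopenta[b]pyran-2(3H)-one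
Conditions: Cu(OAc)2·H2O (5 mol %), 1,2-bis(diphenylphosphino)benzene (5 mol %), (EtO)2MeSiH, t-BuOH, toluene, 0 → 23 °C
Reagents that add atoms: none
Why: Copper hydride conjugate reduction of a β,β-disubstituted unsaturated lactone, which with 2,4-dienoates is expected to take the 1,4 course; hydride should enter at C4 on the face opposite the pseudo-axial 7a-alkynyl group, placing the C4 methyl cis to that group (4R, the future C9).

**Step 14**
Reactants: 20 the saturated lactone from step 13; 7 3-(bromomethyl)-4-chloro-5,6-dimethyl-2H-pyran-2-one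
Product: 22 (3R,4R,6S,7aR)-6-[(tert-butyldimethylsilyl)oxy]-3-[(4-chloro-5,6-dimethyl-2-oxo-2H-pyran-3-yl)methyl]-4,7,7-trimethyl-7a-[(trimethylsilyl)ethynyl]-4,6,7,7a-tetrahydrocyclopenta[b]pyran-2(3H)-one, via lithium lactone enolate 21 (not isolated)
Conditions: LDA, THF, −78 °C; then 7, −78 → −40 °C
Reagents that add atoms: none
Why: SN2 alkylation of the lactone enolate by the reactive allylic-type bromide on the face anti to both the adjacent C4 methyl and the 7a-alkynyl group should give the 3,4-trans product (3R, the future C8); the C–Cl bond of 7 is not attacked at this temperature.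

**Step 15**
Reactants: 22 the alkylated lactone from step 14
Product: 23 (3R,4R,6S,7aR)-3-[(4-chloro-5,6-dimethyl-2-oxo-2H-pyran-3-yl)methyl]-7a-ethynyl-6-hydroxy-4,7,7-trimethyl-4,6,7,7a-tetrahydrocyclopenta[b]pyran-2(3H)-one
Conditions: TBAF, AcOH, THF, 0 → 23 °C
Reagents that add atoms: none
Why: Buffered fluoride cleaves both the O–Si bond and the alkynyl C–Si bond, while the buffer protects the lactone and the chloropyranone from base.

**Step 16**
Reactants: 23 the hydroxy alkyne from step 15
Product: 24 (3R,4R,7aR)-3-[(4-chloro-5,6-dimethyl-2-oxo-2H-pyran-3-yl)methyl]-7a-ethynyl-4,7,7-trimethyl-4,7-dihydrocyclopenta[b]pyran-2,6(3H,7aH)-dione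
Conditions: Dess–Martin periodinane, CH2Cl2, 23 °C
Reagents that add atoms: none
Why: Dess–Martin oxidation of the allylic alcohol gives the cyclopentenone of ring D directly and removes the relay stereocentre.

**Step 17**
Reactants: 24 the ethynyl enone from step 16
Product: 25 (3R,4R,7aR)-7a-acetyl-3-[(4-chloro-5,6-dimethyl-2-oxo-2H-pyran-3-yl)methyl]-4,7,7-trimethyl-4,7-dihydrocyclopenta[b]pyran-2,6(3H,7aH)-dione
Conditions: Ph3PAuNTf2 (5 mol %), H2O, 1,4-dioxane, 60 °C
Reagents that add atoms: water, O
Why: Gold-catalysed Markovnikov hydration of the terminal alkyne gives the methyl ketone; acyloxy migration is blocked because the lactone carbonyl oxygen points away from the alkyne, and ionisation at the tertiary centre is disfavoured by the adjacent enone.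

**Step 18**
Reactants: 25 the acetyl δ-lactone from step 17
Product: 27 (8R,9R,14R)-16,17-didehydro-16,17-dideoxy-29 (tetracyclic enol ether with C17(–O–C4)=C16H–C15(=O) and free 14-OH), via potassium diketonate 26 (not isolated)
Conditions: KHMDS (1.1 equiv), THF, −78 °C; then 18-crown-6, −78 → 23 °C
Reagents that add atoms: none
Why: Kinetic deprotonation of the acetyl methyl gives an enolate whose carbon adds to the lactone carbonyl C17 (5-exo-trig); the bridged tetrahedral adduct collapses with loss of the tertiary alkoxide O14, a Baker–Venkataraman O→C acyl shift that converts the δ-lactone into the cycloheptane-1,3-dione of ring C (net ring expansion), and internal proton transfer gives diketonate 26. On warming, the enolate oxygen on C17 adds to the vinylogous acyl chloride carbon C4 of ring A and chloride leaves (6-endo-trig addition–elimination), closing ring B through the C4–O bond. The closest precedents are Baker–Venkataraman rearrangements of aliphatic α-acyloxy ketones and O-vinylation of 1,3-diketonates by 4-halo-2-pyranones and 4-chlorocoumarins. No stereocentre is created: the C14–O bond is never broken, C9 is not touched at low temperature, and C8 stays trans to the C9 methyl. The step needs O- over C-attack of the ambident diketonate and reaction at the C17 rather than the C15 oxygen; the potassium/crown-ether ion pair favours O-attack on the hard vinylogous acyl halide, and only the C17 oxygen reaches C4 through a six-membered transition state (the C15 oxygen would need an eight-membered one). One equivalent of base is enough, so the product is not exposed to excess base.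

**Step 19**
Reactants: 27 the enol ether from step 18
Product: 29 CNP0525404.1, (8R,9R,14R,16R,17S), via C16–C17 epoxide 28 (not isolated)
Conditions: DMDO, acetone, −20 → 0 °C; then H2O, THF, pH 7 phosphate buffer, 23 °C
Reagents that add atoms: dimethyldioxirane, CC1(C)OO1; water, O
Why: Rubottom-type oxidation of a β-oxo enol ether; the dioxirane should approach C16=C17 on the face opposite the pseudo-axial 14-OH and the C9 flap of the twisted seven-membered ring (sets 16R), and water opens the epoxide at the acetal carbon C17 with inversion to give the axial, anomerically stabilised 17-OH and the trans B/C fusion.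

**Compound list**

1 | 3-methylpentane-2,4-dione | CC(=O)C(C)C(C)=O | starting material
2 | dilithium dienediolate of 1 | [Li+].[Li+].[O-]C(=C)C(C)=C(C)[O-] | intermediate
3 | 4-methyl-3,5-dioxohexanoic acid | CC(=O)C(C)C(=O)CC(=O)O | intermediate
4 | 4-hydroxy-5,6-dimethyl-2H-pyran-2-one | Cc1oc(=O)cc(O)c1C | intermediate
5 | 4-chloro-5,6-dimethyl-2-oxo-2H-pyran-3-carbaldehyde | Cc1oc(=O)c(C=O)c(Cl)c1C | intermediate
6 | 4-chloro-3-(hydroxymethyl)-5,6-dimethyl-2H-pyran-2-one | Cc1oc(=O)c(CO)c(Cl)c1C | intermediate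
7 | 3-(bromomethyl)-4-chloro-5,6-dimethyl-2H-pyran-2-one | Cc1oc(=O)c(CBr)c(Cl)c1C | intermediate
8 | 2,2-dimethylcyclopentane-1,3-dione | O=C1CCC(=O)C1(C)C | starting material
9 | (S)-3-hydroxy-2,2-dimethylcyclopentan-1-one | O=C1CC[C@H](O)C1(C)C | intermediate
10 | (S)-3-[(tert-butyldimethylsilyl)oxy]-2,2-dimethylcyclopentan-1-one | O=C1CC[C@H](O[Si](C)(C)C(C)(C)C)C1(C)C | intermediate
11 | (S)-4-[(tert-butyldimethylsilyl)oxy]-5,5-dimethylcyclopent-2-en-1-one | O=C1C=C[C@H](O[Si](C)(C)C(C)(C)C)C1(C)C | intermediate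
12 | (S)-4-[(tert-butyldimethylsilyl)oxy]-2-iodo-5,5-dimethylcyclopent-2-en-1-one | O=C1C(I)=C[C@H](O[Si](C)(C)C(C)(C)C)C1(C)C | intermediate
13 | isopropenylboronic acid pinacol ester | CC(=C)B1OC(C)(C)C(C)(C)O1 | starting material
14 | (S)-4-[(tert-butyldimethylsilyl)oxy]-5,5-dimethyl-2-(prop-1-en-2-yl)cyclopent-2-en-1-one | O=C1C(C(C)=C)=C[C@H](O[Si](C)(C)C(C)(C)C)C1(C)C | intermediate
15 | ethynyltrimethylsilane | C#C[Si](C)(C)C | starting material
16 | acryloyl chloride | C=CC(=O)Cl | starting material
17 | lithium (1R,4S)-4-[(tert-butyldimethylsilyl)oxy]-5,5-dimethyl-2-(prop-1-en-2-yl)-1-[(trimethylsilyl)ethynyl]cyclopent-2-en-1-olate | [Li+].[O-][C@]1(C#C[Si](C)(C)C)C(C(C)=C)=C[C@H](O[Si](C)(C)C(C)(C)C)C1(C)C | intermediate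
18 | (1R,4S)-4-[(tert-butyldimethylsilyl)oxy]-5,5-dimethyl-2-(prop-1-en-2-yl)-1-[(trimethylsilyl)ethynyl]cyclopent-2-en-1-yl acrylate | C=CC(=O)O[C@]1(C#C[Si](C)(C)C)C(C(C)=C)=C[C@H](O[Si](C)(C)C(C)(C)C)C1(C)C | intermediate
19 | (6S,7aR)-6-[(tert-butyldimethylsilyl)oxy]-4,7,7-trimethyl-7a-[(trimethylsilyl)ethynyl]-7,7a-dihydrocyclopenta[b]pyran-2(6H)-one | O=C1C=C(C)C2=C[C@H](O[Si](C)(C)C(C)(C)C)C(C)(C)[C@]2(C#C[Si](C)(C)C)O1 | intermediate
20 | (4R,6S,7aR)-6-[(tert-butyldimethylsilyl)oxy]-4,7,7-trimethyl-7a-[(trimethylsilyl)ethynyl]-4,6,7,7a-tetrahydrocyclopenta[b]pyran-2(3H)-one | O=C1C[C@@H](C)C2=C[C@H](O[Si](C)(C)C(C)(C)C)C(C)(C)[C@]2(C#C[Si](C)(C)C)O1 | intermediate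
21 | lithium enolate of lactone 20 | [Li+].[O-]C1=C[C@@H](C)C2=C[C@H](O[Si](C)(C)C(C)(C)C)C(C)(C)[C@]2(C#C[Si](C)(C)C)O1 | intermediate
22 | (3R,4R,6S,7aR)-6-[(tert-butyldimethylsilyl)oxy]-3-[(4-chloro-5,6-dimethyl-2-oxo-2H-pyran-3-yl)methyl]-4,7,7-trimethyl-7a-[(trimethylsilyl)ethynyl]-4,6,7,7a-tetrahydrocyclopenta[b]pyran-2(3H)-one | O=C1[C@H](Cc3c(Cl)c(C)c(C)oc3=O)[C@@H](C)C2=C[C@H](O[Si](C)(C)C(C)(C)C)C(C)(C)[C@]2(C#C[Si](C)(C)C)O1 | intermediate
23 | (3R,4R,6S,7aR)-3-[(4-chloro-5,6-dimethyl-2-oxo-2H-pyran-3-yl)methyl]-7a-ethynyl-6-hydroxy-4,7,7-trimethyl-4,6,7,7a-tetrahydrocyclopenta[b]pyran-2(3H)-one | O=C1[C@H](Cc3c(Cl)c(C)c(C)oc3=O)[C@@H](C)C2=C[C@H](O)C(C)(C)[C@]2(C#C)O1 | intermediate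
24 | (3R,4R,7aR)-3-[(4-chloro-5,6-dimethyl-2-oxo-2H-pyran-3-yl)methyl]-7a-ethynyl-4,7,7-trimethyl-4,7-dihydrocyclopenta[b]pyran-2,6(3H,7aH)-dione | O=C1[C@H](Cc3c(Cl)c(C)c(C)oc3=O)[C@@H](C)C2=CC(=O)C(C)(C)[C@]2(C#C)O1 | intermediate
25 | (3R,4R,7aR)-7a-acetyl-3-[(4-chloro-5,6-dimethyl-2-oxo-2H-pyran-3-yl)methyl]-4,7,7-trimethyl-4,7-dihydrocyclopenta[b]pyran-2,6(3H,7aH)-dione | O=C1[C@H](Cc3c(Cl)c(C)c(C)oc3=O)[C@@H](C)C2=CC(=O)C(C)(C)[C@]2(C(C)=O)O1 | intermediate
26 | potassium (8R,9R,14R)-diketonate: ring C 15,17-dione enolate with free 14-OH and pendant 4-chloropyranone on C7 | [K+].[O-]C1=CC(=O)[C@@]2(O)C(=CC(=O)C2(C)C)[C@H](C)[C@H]1Cc1c(Cl)c(C)c(C)oc1=O | intermediate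
27 | (8R,9R,14R)-16,17-didehydro-16,17-dideoxy-29 (tetracyclic enol ether) | Cc1oc(=O)c2c(c1C)OC1=CC(=O)[C@@]3(O)C(=CC(=O)C3(C)C)[C@H](C)[C@H]1C2 | intermediate
28 | (8R,9R,14R,16R,17R)-16,17-epoxide of 27 | Cc1oc(=O)c2c(c1C)O[C@]13O[C@@H]3C(=O)[C@@]4(O)C(=CC(=O)C4(C)C)[C@H](C)[C@H]1C2 | intermediate
29 | CNP0525404.1, (8R,9R,14R,16R,17S) | Cc1oc(=O)c2c(c1C)O[C@]1(O)[C@H](O)C(=O)[C@@]3(O)C(=CC(=O)C3(C)C)[C@H](C)[C@H]1C2 | target

**Totals**

Total step count: 19. Longest linear sequence: 14 steps (8 → 29, steps 6–19); the pyranone branch (steps 1–5) joins at step 14.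

**Three steps most likely to fail**

Step 18. The ambident diketonate may attack pyranone C4 through carbon C16 instead of oxygen. The transient bridged alkoxide may capture C4 before it collapses, giving a bridged ketal. γ-Deprotonation of the cyclopentenone may scramble C9. The fallback sets out from 25 and comes back at 27, and separates the two events. Soft enolisation with MgBr2·OEt2 and i-Pr2NEt in CH2Cl2 carries out only the O→C acyl shift, because the magnesium chelate of the diketone does not attack C4; this allows isolation of the hydroxy diketone (8R,9R,14R)-14-hydroxy-15,17-dione F1. Ring B is then closed by a copper-catalysed intramolecular O-vinylation (Ullmann-type; CuI, 1,10-phenanthroline, Cs2CO3, toluene, 80 °C), a reaction that is O-selective for 1,3-diketones, to give 27.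

Step 19. Oxygen transfer to C16=C17 may occur on the wrong face. The pyranone or cyclopentenone double bonds may be epoxidised in competition. The 14-OH may open the epoxide transannularly. The fallback sets out from 27 and comes back at 29, and oxidises the free diketone instead of the enol ether. Mild acid hydrolysis of the vinylogous ester (0.1 M HCl, THF/H2O) cleaves the C17–O bond and leaves the oxygen on pyranone C4, giving the ring-opened 4-hydroxypyranone diketone F2. Its dianion (KHMDS, 2 equiv) is hydroxylated at C16 with 2-(phenylsulfonyl)-3-phenyloxaziridine to the open-chain 16-hydroxy-15,17-dione F3, which is not isolated. On neutralisation F3 closes by hemiketalisation of the pyranone hydroxyl onto C17, and the labile C16/C17 pair settles under thermodynamic control to 29.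

Step 13. Hydride may be transferred 1,6 to the dienyl lactone instead of 1,4, or the facial selectivity at C4 may be poor. The fallback sets out from 12 and comes back at 20; it replaces substrate control by auxiliary control and bypasses steps 10–13. Lithium (trimethylsilyl)acetylide adds to iodoenone 12 anti to the silyloxy group to give the tertiary alcohol (1R,4S)-4-[(tert-butyldimethylsilyl)oxy]-2-iodo-5,5-dimethyl-1-[(trimethylsilyl)ethynyl]cyclopent-2-en-1-ol F4. Iodine–magnesium exchange with i-PrMgCl·LiCl (2 equiv, the first deprotonates the alcohol), then CuBr·SMe2 and (S)-3-[(E)-but-2-enoyl]-4-phenyloxazolidin-2-one, effect a copper-mediated conjugate addition on the face opposite the phenyl group. This gives the (3R)-butanoyl imide (S)-3-{(R)-3-[(3S,5R)-3-[(tert-butyldimethylsilyl)oxy]-5-hydroxy-4,4-dimethyl-5-[(trimethylsilyl)ethynyl]cyclopent-1-en-1-yl]butanoyl}-4-phenyloxazolidin-2-one F5. Catalytic NaH in THF then lets the tertiary alkoxide acylate itself on the imide, releasing the auxiliary and giving lactone 20.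

**Further compounds**

F1 | step 18 | (8R,9R,14R)-14-hydroxy-15,17-dione with pendant 4-chloropyranone (keto form of 26) | O=C1CC(=O)[C@@]2(O)C(=CC(=O)C2(C)C)[C@H](C)[C@H]1Cc1c(Cl)c(C)c(C)oc1=O
F2 | step 19 | (8R,9R,14R)-ring-opened 15,17-dione bearing the 4-hydroxy-5,6-dimethyl-2-oxo-2H-pyran-3-ylmethyl group on C8 | Cc1oc(=O)c(C[C@H]2C(=O)CC(=O)[C@@]3(O)C(=CC(=O)C3(C)C)[C@@H]2C)c(O)c1C
F3 | step 19 | (8R,9R,14R)-open-chain 16-hydroxy-15,17-dione (ring–chain tautomer of 29, C16 labile) | Cc1oc(=O)c(C[C@H]2C(=O)C(O)C(=O)[C@@]3(O)C(=CC(=O)C3(C)C)[C@@H]2C)c(O)c1C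
F4 | step 13 | (1R,4S)-4-[(tert-butyldimethylsilyl)oxy]-2-iodo-5,5-dimethyl-1-[(trimethylsilyl)ethynyl]cyclopent-2-en-1-ol | C[Si](C)(C)C#C[C@@]1(O)C(I)=C[C@H](O[Si](C)(C)C(C)(C)C)C1(C)C
F5 | step 13 | (S)-3-{(R)-3-[(3S,5R)-3-[(tert-butyldimethylsilyl)oxy]-5-hydroxy-4,4-dimethyl-5-[(trimethylsilyl)ethynyl]cyclopent-1-en-1-yl]butanoyl}-4-phenyloxazolidin-2-one | O=C(C[C@@H](C)C1=C[C@H](O[Si](C)(C)C(C)(C)C)C(C)(C)[C@@]1(O)C#C[Si](C)(C)C)N1[C@@H](c2ccccc2)COC1=O
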